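The route rests on disconnecting the C5–C6 bond of the carbocycle (chromene numbering), the bond between the quaternary carbon that carries CH3 and CH2CO2H and the CH carbon that carries CMe2CO2H. A δ-lactone fused to the finished oxane, with an (E)-alkenyl group on its carbinol carbon, is contracted by an Ireland–Claisen rearrangement of its silyl ketene acetal. One operation forms the C5–C6 bond, closes the carbocycle as the last ring, and sets quaternary C5 and its neighbour C6 by chirality transfer from the lactone carbinol. It exploits the vicinal C5/C6 pair flanked by C7–C8 and the ether carbon C8a; the lactone carbonyl becomes the C5 methyl, and the oxirane is already present.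

Key step: step 12

Remark: locants C2–C8a in the comments are those of the 2H-chromene skeleton of the target (O1; C2 carries CH3 and the oxirane; C5 is the quaternary carbon; C6 carries CMe2CO2H; C8a is the ether carbon at the ring fusion).
Assumption: L-(+)-diethyl tartrate gives the (2S,3S)-epoxy alcohols from both (E)-allylic alcohols, as it does from geraniol; compounds 20–24 are mixtures of epimers at the lactone α-carbon, which becomes planar in 25 and 26.

Step 1
Reactants: 1 geranyl acetate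
Product: 2 (2E,6E)-8-hydroxy-3,7-dimethylocta-2,6-dien-1-yl acetate
Conditions: SeO2 (cat.), t-BuOOH, salicylic acid (cat.), CH2Cl2, rt
Reagents that add atoms: tert-butyl hydroperoxide CC(C)(C)OO (the new oxygen, passed on through catalytic SeO2)
Why: Riley allylic oxidation in its catalytic form (ene reaction, then [2,3]-shift) should hydroxylate the (E)-methyl group of the more electron-rich terminal alkene and leave the allylic acetate end alone.

Step 2
Reactants: 2 hydroxy acetate
Product: 4 (2E)-5-[(2S,3S)-3-(hydroxymethyl)-3-methyloxiran-2-yl]-3-methylpent-2-en-1-ol, via epoxy acetate 3 (not isolated)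
Conditions: Ti(OiPr)4 (cat.), L-(+)-DET, t-BuOOH, 4 Å MS, CH2Cl2, −20 °C; then K2CO3 (cat.), MeOH, 0 °C
Reagents that add atoms: tert-butyl hydroperoxide CC(C)(C)OO
Why: Katsuki–Sharpless asymmetric epoxidation of the only free allylic alcohol should set both oxirane centres as (2S,3S) by reagent control, and transesterification then frees the second allylic alcohol.

Step 3
Reactants: 5 3-bromobut-3-en-1-ol; 6 benzyl bromide
Product: 7 benzyl 3-bromobut-3-en-1-yl ether
Conditions: NaH, THF, 0 °C → rt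
Reagents that add atoms: none
Why: Williamson ether synthesis; the vinylic bromide is inert to the alkoxide.

Step 4
Reactants: 4 epoxy diol; 7 bromoalkene
Product: 9 (2R,3S,6E)-3-[4-(benzyloxy)but-1-en-2-yl]-2,6-dimethyloct-6-ene-1,2,8-triol, via Grignard reagent 8 (not isolated)
Conditions: 7, Mg, THF, 50 °C (gives 8); 4, MeMgBr (2.0 equiv), THF, −40 °C; then 8, CuBr·SMe2 (10 mol%), −40 → 0 °C; aq NH4Cl
Reagents that add atoms: none
Why: copper-catalysed SN2 opening of the 2,3-epoxy alcohol by the alkenyl Grignard reagent should occur at the secondary oxirane carbon (the other is fully substituted) with inversion, which sets the CH centre and keeps the tertiary carbinol centre from step 2.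

Step 5
Reactants: 9 triol
Product: 11 (1S)-1-[(2R,5S,6R)-5-[4-(benzyloxy)but-1-en-2-yl]-6-(hydroxymethyl)-2,6-dimethyloxan-2-yl]ethane-1,2-diol, via epoxy triol 10 (not isolated)
Conditions: Ti(OiPr)4 (1.1 equiv), L-(+)-DET, t-BuOOH, 4 Å MS, CH2Cl2, −20 °C; then CSA (cat.), CH2Cl2, 0 °C → rt
Reagents that add atoms: tert-butyl hydroperoxide CC(C)(C)OO
Why: a second Sharpless epoxidation (reagent control, (2S,3S)) is followed by acid-catalysed 6-exo opening of the oxirane by the tertiary hydroxyl at the tertiary carbon with inversion, which closes the oxane, sets its quaternary ether centre and keeps the secondary carbinol centre.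

Step 6
Reactants: 11 oxane triol
Product: 13 [(2R,3S,6R)-3-[4-(benzyloxy)but-1-en-2-yl]-2,6-dimethyl-6-[(2S)-oxiran-2-yl]oxan-2-yl]methanol, via monotosylate 12 (not isolated)
Conditions: TsCl, Bu2SnO (cat.), Et3N, CH2Cl2, 0 °C; then K2CO3, MeOH, rt
Reagents that add atoms: none
Why: stannylene-mediated sulfonylation should pick the primary hydroxyl of the 1,2-diol, and intramolecular Williamson displacement by the neighbouring secondary alkoxide closes the terminal oxirane with retention at its CH centre.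

Step 7
Reactants: 13 oxirane alcohol
Product: 14 (2R,3S,6R)-3-[4-(benzyloxy)but-1-en-2-yl]-2,6-dimethyl-6-[(2S)-oxiran-2-yl]oxane-2-carbaldehyde
Conditions: Dess–Martin periodinane, NaHCO3, CH2Cl2, rt
Reagents that add atoms: none
Why: Dess–Martin oxidation of the neopentyl primary alcohol gives an aldehyde that cannot epimerise (quaternary α-carbon), and the buffered medium spares the oxirane.

Step 8
Reactants: 15 2,2-dimethylbut-3-ynoic acid; 6 benzyl bromide
Product: 16 benzyl 2,2-dimethylbut-3-ynoate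
Conditions: K2CO3, DMF, rt
Reagents that add atoms: none
Why: O-alkylation of the carboxylate (SN2) gives a pivalate-type benzyl ester that resists nucleophiles in the later steps.

Step 9
Reactants: 16 alkyne ester; 14 aldehyde
Product: 19 benzyl (3E,5R)-5-[(2R,3S,6R)-3-[4-(benzyloxy)but-1-en-2-yl]-2,6-dimethyl-6-[(2S)-oxiran-2-yl]oxan-2-yl]-5-hydroxy-2,2-dimethylpent-3-enoate, via alkenylzirconocene 17 (not isolated), via alkenylzinc 18 (not isolated)
Conditions: 16, Cp2Zr(H)Cl, CH2Cl2, rt; Me2Zn, toluene, −65 °C; then 14, −65 → 0 °C; aq NH4Cl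
Reagents that add atoms: none
Why: Schwartz hydrozirconation gives the (E)-alkenyl metal, and after transmetalation to zinc the 1,2-addition should pass through the Cram chelate (zinc bridging the aldehyde and ring-ether oxygens), so the alkenyl group enters from the side of the methyl group and gives the (5R)-carbinol.

Step 10
Reactants: 19 allylic alcohol
Product: 21 benzyl (3E,5R)-5-[(2R,3S,6R)-3-[4-(benzyloxy)-1-hydroxybutan-2-yl]-2,6-dimethyl-6-[(2S)-oxiran-2-yl]oxan-2-yl]-5-hydroxy-2,2-dimethylpent-3-enoate (both epimers at the butan-2-yl carbon), via alkylborane 20 (not isolated)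
Conditions: 9-BBN, THF, 0 °C → rt; then H2O2, aq NaOH, 0 °C
Reagents that add atoms: hydrogen peroxide OO
Why: anti-Markovnikov hydroboration with 9-BBN should touch only the 1,1-disubstituted alkene (the hindered (E)-alkene, the ester and the oxirane are inert), and the configuration of the new CH centre does not matter because it is enolised in step 12.

Step 11
Reactants: 21 diol
Product: 24 benzyl (3E)-4-[(2R,4aS,8R,8aR)-5-[2-(benzyloxy)ethyl]-2,8a-dimethyl-6-oxo-2-[(2S)-oxiran-2-yl]octahydropyrano[3,4-b]pyran-8-yl]-2,2-dimethylbut-3-enoate (both C5 epimers), via hydroxy aldehyde 22 (not isolated), via lactol 23 (not isolated)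
Conditions: TEMPO (cat.), PhI(OAc)2, CH2Cl2, rt
Reagents that add atoms: none
Why: oxidative lactonisation of a 1,5-diol: the primary alcohol is oxidised first, the aldehyde closes to the six-membered lactol with the allylic hydroxyl, and the lactol is oxidised on to the δ-lactone.

Step 12
Reactants: 24 lactone
Product: 28 (2R,4aS,5S,6R,8aS)-6-[1-(benzyloxy)-2-methyl-1-oxopropan-2-yl]-5-[2-(benzyloxy)ethyl]-2,8a-dimethyl-2-[(2S)-oxiran-2-yl]-3,4,4a,5,6,8a-hexahydro-2H-chromene-5-carboxylic acid, via lithium enolate 25 (not isolated), via silyl ketene acetal 26 (not isolated), via trimethylsilyl ester 27 (not isolated)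
Conditions: LiN(iPr)2, THF, −78 °C; Me3SiCl, Et3N, −78 °C → rt; then toluene, 110–140 °C (sealed tube); H2O, THF
Reagents that add atoms: none
Why: LiN(iPr)2 removes the only acidic proton (the lactone α-H; the benzyl ester has no α-hydrogen) and Me3SiCl traps the enolate as ketene acetal 26, whose O–C=C unit and the alkenyl group on the lactone carbinol carbon form an allyl vinyl ether that undergoes a suprafacial [3,3] shift. The closest known reaction is the Ireland–Claisen rearrangement of lactone silyl ketene acetals, by which 6-alkenyl δ-lactones are contracted to cyclohex-3-enecarboxylic acids. The carbocycle is closed by this ring contraction through a boat-like six-membered array (the C5–C6 bond forms as the lactone C–O bond breaks), the trans-fused oxane holding the lactone in the half-chair that places the alkenyl group axial over the ketene acetal. C5 is set because the alkenyl group can reach only the face of the ketene acetal on which the (R)-carbinol centre holds it, so the carboxyl carbon ends cis to the C8a methyl group and the CH2CH2OBn arm trans to it. C6 is set by the E geometry of the alkene, since only the rotamer with the allylic C–O bond perpendicular to the π bond can react, and it turns the CMe2CO2Bn group away from the ring, cis to the new carboxyl group. The step needs rearrangement to outrun silyl migration and β-elimination, which the absence of a leaving group β to the enolate and the preorganised axial alkenyl group should secure; water then cleaves silyl ester 27.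

Step 13
Reactants: 28 acid
Product: 30 benzyl 2-[(2R,4aS,5S,6S,8aS)-5-[2-(benzyloxy)ethyl]-5-(hydroxymethyl)-2,8a-dimethyl-2-[(2S)-oxiran-2-yl]-3,4,4a,5,6,8a-hexahydro-2H-chromen-6-yl]-2-methylpropanoate, via acyl imidazolide 29 (not isolated)
Conditions: 1,1'-carbonyldiimidazole, THF, 50 °C; then NaBH4, H2O, 0 °C
Reagents that add atoms: none
Why: the hindered acid is activated as its acyl imidazolide, which NaBH4 should reduce to the primary alcohol while the pivalate-type ester, the oxirane and the alkene are inert to borohydride.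

Step 14
Reactants: 30 alcohol
Product: 31 benzyl 2-[(2R,4aS,5S,6S,8aS)-5-[2-(benzyloxy)ethyl]-5-{[(1H-imidazol-1-ylcarbonothioyl)oxy]methyl}-2,8a-dimethyl-2-[(2S)-oxiran-2-yl]-3,4,4a,5,6,8a-hexahydro-2H-chromen-6-yl]-2-methylpropanoate
Conditions: 1,1'-thiocarbonyldiimidazole, DMAP (cat.), ClCH2CH2Cl, 70 °C
Reagents that add atoms: 1,1'-thiocarbonyldiimidazole S=C(n1ccnc1)n1ccnc1
Why: O-thioacylation under neutral conditions prepares the neopentyl alcohol for Barton–McCombie deoxygenation without exposing the oxirane to base or acid.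

Step 15
Reactants: 31 thiocarbonyl derivative
Product: 32 benzyl 2-[(2R,4aS,5R,6S,8aS)-5-[2-(benzyloxy)ethyl]-2,5,8a-trimethyl-2-[(2S)-oxiran-2-yl]-3,4,4a,5,6,8a-hexahydro-2H-chromen-6-yl]-2-methylpropanoate
Conditions: Bu3SnH (0.3 M), AIBN (cat.), toluene, 110 °C
Reagents that add atoms: none
Why: Barton–McCombie radical deoxygenation turns the former lactone carbonyl carbon into the C5 methyl group; the primary radical should be reduced by concentrated Bu3SnH faster than it can add to the ring alkene, and no stereocentre is touched.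

Step 16
Reactants: 32 dibenzyl compound
Product: 33 2-[(2R,4aS,5R,6S,8aS)-5-(2-hydroxyethyl)-2,5,8a-trimethyl-2-[(2S)-oxiran-2-yl]octahydro-2H-chromen-6-yl]-2-methylpropanoic acid
Conditions: H2 (1 atm), 10% Pd/C, EtOAc, rt
Reagents that add atoms: none
Why: heterogeneous hydrogenation should saturate the cis ring alkene and hydrogenolyse the benzyl ester and benzyl ether in one operation, while a non-benzylic, non-allylic oxirane is normally inert under neutral conditions.

Step 17
Reactants: 33 hydroxy acid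
Product: 34 2-[(2R,4aS,5R,6S,8aS)-5-(carboxymethyl)-2,5,8a-trimethyl-2-[(2S)-oxiran-2-yl]octahydro-2H-chromen-6-yl]-2-methylpropanoic acid
Conditions: TEMPO (cat.), PhI(OAc)2, MeCN/pH 7 phosphate buffer, rt
Reagents that add atoms: water O
Why: TEMPO/PhI(OAc)2 oxidation in buffered aqueous acetonitrile takes the primary alcohol through the aldehyde hydrate to the carboxylic acid without opening the oxirane.

Compound list
1 | geranyl acetate [(2E)-3,7-dimethylocta-2,6-dien-1-yl acetate] | CC(=O)OC/C=C(\C)CCC=C(C)C | starting material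
2 | (2E,6E)-8-hydroxy-3,7-dimethylocta-2,6-dien-1-yl acetate | CC(=O)OC/C=C(\C)CC/C=C(\C)CO | intermediate
3 | (2E)-5-[(2S,3S)-3-(hydroxymethyl)-3-methyloxiran-2-yl]-3-methylpent-2-en-1-yl acetate (not isolated) | CC(=O)OC/C=C(\C)CC[C@@H]1O[C@@]1(C)CO | intermediate
4 | (2E)-5-[(2S,3S)-3-(hydroxymethyl)-3-methyloxiran-2-yl]-3-methylpent-2-en-1-ol | OC/C=C(\C)CC[C@@H]1O[C@@]1(C)CO | intermediate
5 | 3-bromobut-3-en-1-ol | OCCC(Br)=C | starting material
6 | benzyl bromide | BrCc1ccccc1 | starting material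
7 | benzyl 3-bromobut-3-en-1-yl ether | C=C(Br)CCOCc1ccccc1 | intermediate
8 | [4-(benzyloxy)but-1-en-2-yl]magnesium bromide (not isolated) | C=C([Mg]Br)CCOCc1ccccc1 | intermediate
9 | (2R,3S,6E)-3-[4-(benzyloxy)but-1-en-2-yl]-2,6-dimethyloct-6-ene-1,2,8-triol | OC/C=C(\C)CC[C@@H](C(=C)CCOCc1ccccc1)[C@@](C)(O)CO | intermediate
10 | (2R,3S)-3-[4-(benzyloxy)but-1-en-2-yl]-5-[(2S,3S)-3-(hydroxymethyl)-2-methyloxiran-2-yl]-2-methylpentane-1,2-diol (not isolated) | OC[C@@H]1O[C@@]1(C)CC[C@@H](C(=C)CCOCc2ccccc2)[C@@](C)(O)CO | intermediate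
11 | (1S)-1-[(2R,5S,6R)-5-[4-(benzyloxy)but-1-en-2-yl]-6-(hydroxymethyl)-2,6-dimethyloxan-2-yl]ethane-1,2-diol | OC[C@]1(C)O[C@@](C)([C@@H](O)CO)CC[C@H]1C(=C)CCOCc2ccccc2 | intermediate
12 | (2S)-2-[(2R,5S,6R)-5-[4-(benzyloxy)but-1-en-2-yl]-6-(hydroxymethyl)-2,6-dimethyloxan-2-yl]-2-hydroxyethyl 4-methylbenzenesulfonate (not isolated) | OC[C@]1(C)O[C@@](C)([C@@H](O)COS(=O)(=O)c2ccc(C)cc2)CC[C@H]1C(=C)CCOCc3ccccc3 | intermediate
13 | [(2R,3S,6R)-3-[4-(benzyloxy)but-1-en-2-yl]-2,6-dimethyl-6-[(2S)-oxiran-2-yl]oxan-2-yl]methanol | OC[C@]1(C)O[C@@](C)([C@@H]2CO2)CC[C@H]1C(=C)CCOCc3ccccc3 | intermediate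
14 | (2R,3S,6R)-3-[4-(benzyloxy)but-1-en-2-yl]-2,6-dimethyl-6-[(2S)-oxiran-2-yl]oxane-2-carbaldehyde | O=C[C@]1(C)O[C@@](C)([C@@H]2CO2)CC[C@H]1C(=C)CCOCc3ccccc3 | intermediate
15 | 2,2-dimethylbut-3-ynoic acid | C#CC(C)(C)C(=O)O | starting material
16 | benzyl 2,2-dimethylbut-3-ynoate | C#CC(C)(C)C(=O)OCc1ccccc1 | intermediate
17 | benzyl (3E)-4-[chlorobis(cyclopentadienyl)zirconio]-2,2-dimethylbut-3-enoate (not isolated) | Cl[Zr](C1C=CC=C1)(C1C=CC=C1)/C=C/C(C)(C)C(=O)OCc1ccccc1 | intermediate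
18 | benzyl (3E)-2,2-dimethyl-4-(methylzincio)but-3-enoate (not isolated) | C[Zn]/C=C/C(C)(C)C(=O)OCc1ccccc1 | intermediate
19 | benzyl (3E,5R)-5-[(2R,3S,6R)-3-[4-(benzyloxy)but-1-en-2-yl]-2,6-dimethyl-6-[(2S)-oxiran-2-yl]oxan-2-yl]-5-hydroxy-2,2-dimethylpent-3-enoate | O[C@H](/C=C/C(C)(C)C(=O)OCc1ccccc1)[C@]2(C)O[C@@](C)([C@@H]3CO3)CC[C@H]2C(=C)CCOCc4ccccc4 | intermediate
20 | B-alkyl-9-borabicyclo[3.3.1]nonane adduct of 19 at the terminal CH2 of the 1,1-disubstituted alkene (not isolated) | O[C@H](/C=C/C(C)(C)C(=O)OCc1ccccc1)[C@]2(C)O[C@@](C)([C@@H]3CO3)CC[C@H]2C(CB4C5CCCC4CCC5)CCOCc6ccccc6 | intermediate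
21 | benzyl (3E,5R)-5-[(2R,3S,6R)-3-[4-(benzyloxy)-1-hydroxybutan-2-yl]-2,6-dimethyl-6-[(2S)-oxiran-2-yl]oxan-2-yl]-5-hydroxy-2,2-dimethylpent-3-enoate (both epimers at the butan-2-yl carbon) | O[C@H](/C=C/C(C)(C)C(=O)OCc1ccccc1)[C@]2(C)O[C@@](C)([C@@H]3CO3)CC[C@H]2C(CO)CCOCc4ccccc4 | intermediate
22 | benzyl (3E,5R)-5-[(2R,3S,6R)-3-[4-(benzyloxy)-1-oxobutan-2-yl]-2,6-dimethyl-6-[(2S)-oxiran-2-yl]oxan-2-yl]-5-hydroxy-2,2-dimethylpent-3-enoate (not isolated) | O[C@H](/C=C/C(C)(C)C(=O)OCc1ccccc1)[C@]2(C)O[C@@](C)([C@@H]3CO3)CC[C@H]2C(C=O)CCOCc4ccccc4 | intermediate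
23 | benzyl (3E)-4-[(2R,4aS,8R,8aR)-5-[2-(benzyloxy)ethyl]-6-hydroxy-2,8a-dimethyl-2-[(2S)-oxiran-2-yl]octahydropyrano[3,4-b]pyran-8-yl]-2,2-dimethylbut-3-enoate (lactol; not isolated) | OC1O[C@H](/C=C/C(C)(C)C(=O)OCc2ccccc2)[C@]3(C)O[C@@](C)([C@@H]4CO4)CC[C@H]3C1CCOCc5ccccc5 | intermediate
24 | benzyl (3E)-4-[(2R,4aS,8R,8aR)-5-[2-(benzyloxy)ethyl]-2,8a-dimethyl-6-oxo-2-[(2S)-oxiran-2-yl]octahydropyrano[3,4-b]pyran-8-yl]-2,2-dimethylbut-3-enoate (both C5 epimers) | O=C1O[C@H](/C=C/C(C)(C)C(=O)OCc2ccccc2)[C@]3(C)O[C@@](C)([C@@H]4CO4)CC[C@H]3C1CCOCc5ccccc5 | intermediate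
25 | lithium enolate of lactone 24 (C5=C6 enolate of the pyranopyranone; not isolated) | [Li]OC=1O[C@H](/C=C/C(C)(C)C(=O)OCc2ccccc2)[C@]3(C)O[C@@](C)([C@@H]4CO4)CC[C@H]3C=1CCOCc5ccccc5 | intermediate
26 | O-trimethylsilyl ketene acetal of lactone 24 (6-trimethylsilyloxy-4a,8a-dihydro-pyrano[3,4-b]pyran with C5=C6; not isolated) | C[Si](C)(C)OC=1O[C@H](/C=C/C(C)(C)C(=O)OCc2ccccc2)[C@]3(C)O[C@@](C)([C@@H]4CO4)CC[C@H]3C=1CCOCc5ccccc5 | intermediate
27 | trimethylsilyl ester of acid 28 (not isolated) | CC(C)(C(=O)OCc1ccccc1)[C@H]2C=C[C@]3(C)O[C@@](C)([C@@H]4CO4)CC[C@H]3[C@]2(C(=O)O[Si](C)(C)C)CCOCc5ccccc5 | intermediate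
28 | (2R,4aS,5S,6R,8aS)-6-[1-(benzyloxy)-2-methyl-1-oxopropan-2-yl]-5-[2-(benzyloxy)ethyl]-2,8a-dimethyl-2-[(2S)-oxiran-2-yl]-3,4,4a,5,6,8a-hexahydro-2H-chromene-5-carboxylic acid | CC(C)(C(=O)OCc1ccccc1)[C@H]2C=C[C@]3(C)O[C@@](C)([C@@H]4CO4)CC[C@H]3[C@]2(C(=O)O)CCOCc5ccccc5 | intermediate
29 | 1H-imidazol-1-yl ketone (acyl imidazolide) of acid 28 (not isolated) | CC(C)(C(=O)OCc1ccccc1)[C@H]2C=C[C@]3(C)O[C@@](C)([C@@H]4CO4)CC[C@H]3[C@]2(C(=O)n6ccnc6)CCOCc5ccccc5 | intermediate
30 | benzyl 2-[(2R,4aS,5S,6S,8aS)-5-[2-(benzyloxy)ethyl]-5-(hydroxymethyl)-2,8a-dimethyl-2-[(2S)-oxiran-2-yl]-3,4,4a,5,6,8a-hexahydro-2H-chromen-6-yl]-2-methylpropanoate | CC(C)(C(=O)OCc1ccccc1)[C@H]2C=C[C@]3(C)O[C@@](C)([C@@H]4CO4)CC[C@H]3[C@]2(CO)CCOCc5ccccc5 | intermediate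
31 | benzyl 2-[(2R,4aS,5S,6S,8aS)-5-[2-(benzyloxy)ethyl]-5-{[(1H-imidazol-1-ylcarbonothioyl)oxy]methyl}-2,8a-dimethyl-2-[(2S)-oxiran-2-yl]-3,4,4a,5,6,8a-hexahydro-2H-chromen-6-yl]-2-methylpropanoate | CC(C)(C(=O)OCc1ccccc1)[C@H]2C=C[C@]3(C)O[C@@](C)([C@@H]4CO4)CC[C@H]3[C@]2(COC(=S)n6ccnc6)CCOCc5ccccc5 | intermediate
32 | benzyl 2-[(2R,4aS,5R,6S,8aS)-5-[2-(benzyloxy)ethyl]-2,5,8a-trimethyl-2-[(2S)-oxiran-2-yl]-3,4,4a,5,6,8a-hexahydro-2H-chromen-6-yl]-2-methylpropanoate | CC(C)(C(=O)OCc1ccccc1)[C@H]2C=C[C@]3(C)O[C@@](C)([C@@H]4CO4)CC[C@H]3[C@]2(C)CCOCc5ccccc5 | intermediate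
33 | 2-[(2R,4aS,5R,6S,8aS)-5-(2-hydroxyethyl)-2,5,8a-trimethyl-2-[(2S)-oxiran-2-yl]octahydro-2H-chromen-6-yl]-2-methylpropanoic acid | CC(C)(C(=O)O)[C@H]1CC[C@]2(C)O[C@@](C)([C@@H]3CO3)CC[C@H]2[C@]1(C)CCO | intermediate
34 | 2-[(2R,4aS,5R,6S,8aS)-5-(carboxymethyl)-2,5,8a-trimethyl-2-[(2S)-oxiran-2-yl]octahydro-2H-chromen-6-yl]-2-methylpropanoic acid | CC(C)(C(=O)O)[C@H]1CC[C@]2(C)O[C@@](C)([C@@H]3CO3)CC[C@H]2[C@]1(C)CC(=O)O | target

Total step count: 17. Longest linear sequence: 15 steps (steps 1, 2, 4 to 7 and 9 to 17, from geranyl acetate).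

Steps most likely to fail

Step 12. The trans-fused oxane holds the lactone in a half-chair in which the C–O bond that must break starts close to the plane of the ketene acetal, and the new bond joins a quaternary carbon to a carbon next to CMe2. The rearrangement may therefore be slow enough for O-to-C silyl migration or loss of the silyl group to drain the ketene acetal. The fallback sets out from lactone 24. i-Bu2AlH (CH2Cl2, −78 °C) would reduce it to lactol 23, and MsCl/Et3N would dehydrate 23 to the cyclic enol ether F1. Heating (xylene, 180 °C, sealed tube) would then bring about the Claisen rearrangement of this neutral allyl vinyl ether, the known thermal route from 2-alkenyl-3,4-dihydro-2H-pyrans to cyclohex-3-enecarbaldehydes, to give aldehyde F2. NaBH4 (MeOH, 0 °C) would reduce F2 to alcohol 30, where the route is rejoined. No enolate or silyl group is involved and a higher temperature is tolerated.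

Step 9. Facial selectivity may be poor or reversed: the ring-ether oxygen lies between two quaternary carbons and may not chelate, in which case Felkin–Anh attack would prevail. The fallback again sets out from aldehyde 14 and alkyne 16 and accepts the (5S)-epimer F3 as the main adduct. Dess–Martin periodinane would oxidise it to enone F4, and K(s-Bu)3BH (THF, −78 °C) would reduce F4 by 1,2-addition under Felkin–Anh control (hydride anti to the ring C–O bond), which should give 19, where the route is rejoined. The carbinol centre is then set by hydride delivery instead of by C–C bond formation.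

Step 16. Saturation of the shielded ring alkene may be slow, and long exposure to Pd and H2 could then lead to hydrogenolysis of the oxirane C–O bond. The fallback sets out from 32. Homogeneous hydrogenation with [Ir(cod)(PCy3)(py)]PF6 (H2, CH2Cl2, rt) would reduce only the alkene and give the saturated dibenzyl compound F5. A short hydrogenolysis (H2, Pd(OH)2/C, EtOAc) would then remove the two benzyl groups and give 33, where the route is rejoined.

Further compounds
F1 | step 12 | benzyl (3E)-4-[(2R,4aS,8R,8aR)-5-[2-(benzyloxy)ethyl]-2,8a-dimethyl-2-[(2S)-oxiran-2-yl]-3,4,4a,8a-tetrahydro-2H,8H-pyrano[3,4-b]pyran-8-yl]-2,2-dimethylbut-3-enoate (cyclic enol ether, C5=C6) | C=1O[C@H](/C=C/C(C)(C)C(=O)OCc2ccccc2)[C@]3(C)O[C@@](C)([C@@H]4CO4)CC[C@H]3C=1CCOCc5ccccc5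
F2 | step 12 | benzyl 2-[(2R,4aS,5S,6S,8aS)-5-[2-(benzyloxy)ethyl]-5-formyl-2,8a-dimethyl-2-[(2S)-oxiran-2-yl]-3,4,4a,5,6,8a-hexahydro-2H-chromen-6-yl]-2-methylpropanoate | CC(C)(C(=O)OCc1ccccc1)[C@H]2C=C[C@]3(C)O[C@@](C)([C@@H]4CO4)CC[C@H]3[C@]2(C=O)CCOCc5ccccc5
F3 | step 9 | benzyl (3E,5S)-5-[(2R,3S,6R)-3-[4-(benzyloxy)but-1-en-2-yl]-2,6-dimethyl-6-[(2S)-oxiran-2-yl]oxan-2-yl]-5-hydroxy-2,2-dimethylpent-3-enoate | O[C@@H](/C=C/C(C)(C)C(=O)OCc1ccccc1)[C@]2(C)O[C@@](C)([C@@H]3CO3)CC[C@H]2C(=C)CCOCc4ccccc4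
F4 | step 9 | benzyl (3E)-5-[(2R,3S,6R)-3-[4-(benzyloxy)but-1-en-2-yl]-2,6-dimethyl-6-[(2S)-oxiran-2-yl]oxan-2-yl]-2,2-dimethyl-5-oxopent-3-enoate | O=C(/C=C/C(C)(C)C(=O)OCc1ccccc1)[C@]2(C)O[C@@](C)([C@@H]3CO3)CC[C@H]2C(=C)CCOCc4ccccc4
F5 | step 16 | benzyl 2-[(2R,4aS,5R,6S,8aS)-5-[2-(benzyloxy)ethyl]-2,5,8a-trimethyl-2-[(2S)-oxiran-2-yl]octahydro-2H-chromen-6-yl]-2-methylpropanoate | CC(C)(C(=O)OCc1ccccc1)[C@H]2CC[C@]3(C)O[C@@](C)([C@@H]4CO4)CC[C@H]3[C@]2(C)CCOCc5ccccc5
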